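**Retrosynthetic overview** (locants C1–C15 follow germacrane numbering of the target)
1. Target ⇐ reagent-controlled epoxidation of the 1(10)Z-alkene of the 6,11-diangelate.
2. The γ-lactone and the C11 tertiary angelate ⇐ benzilic-ester-type 1,2-methyl shift (C12→C11) in a 2-hydroxy-2-methylfuran-3(2H)-one lactol, with acylative capture of the new alkoxide.
3. Ten-membered ring ⇐ C6–C7 aldol closure between a furanone enol silane and an α,β-epoxy aldehyde (sets C6 and C7).
4. Lactol ⇐ β-hydroxy Weinreb amide + 1-ethoxyvinyllithium; C8 ⇐ methyl (S)-oxiran-2-ylacetate opened by a Z-alkenyl metal; chain ⇐ but-2-yn-1-ol, silylpropyne, carboalumination/formaldehyde, Sharpless epoxidation.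
5. Ring order: five-membered furanone → C4–C5 oxirane → ten-membered carbocycle → γ-lactone (by the 1,2-shift) → C1–C10 oxirane.

Assumption: methyl (S)-oxiran-2-ylacetate (11) is taken as commercially available.

This route is a proposal; selectivities in steps 12–14 are reasoned expectations, not measured values.

**Step 1**
Reactants: 1 but-2-yn-1-ol
Product: 3 (Z)-3-iodobut-2-en-1-ol, via cyclic alkenylalanate 2 (not isolated)
Conditions: NaAlH2(OCH2CH2OCH3)2, THF, 0 → 23 °C; then I2, THF, −78 °C
Reagents that add atoms: iodine, II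
Why: Hydroxyl-directed trans-hydroalumination of the propargylic alcohol puts aluminium on C3 in a five-membered alanate, and iodinolysis with retention gives the Z-iodoalkene (future C10 with its C14 methyl).

**Step 2**
Reactants: 3 (Z)-3-iodobut-2-en-1-ol
Product: 4 (Z)-1-bromo-3-iodobut-2-ene
Conditions: CBr4, PPh3, CH2Cl2, 0 °C
Reagents that add atoms: carbon tetrabromide, BrC(Br)(Br)Br
Why: Appel bromination of the primary allylic alcohol is an SN2 process at CH2, so there is no allylic transposition and the Z geometry is kept.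

**Step 3**
Reactants: 4 (Z)-1-bromo-3-iodobut-2-ene; 5 trimethyl(prop-1-yn-1-yl)silane
Product: 8 (Z)-6-iodohept-5-en-1-yne, via lithiated silylpropyne 6 (not isolated), via silyl enyne 7 (not isolated)
Conditions: 5, n-BuLi, THF, −78 → −20 °C; 4, −78 °C; then K2CO3, MeOH, 23 °C
Reagents that add atoms: none
Why: The lithiated silylpropyne alkylates at its propargylic carbon with the allylic bromide (SN2, forms C2–C3) while the alkenyl iodide is inert at −78 °C, and methanolysis removes the alkyne silyl group in the same flask.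

**Step 4**
Reactants: 8 (Z)-6-iodohept-5-en-1-yne
Product: 10 (2E,6Z)-7-iodo-3-methylocta-2,6-dien-1-ol, via alkenylalane 9 (not isolated)
Conditions: AlMe3, Cp2ZrCl2 (25 mol %), CH2Cl2, 0 → 23 °C; then MeLi, THF, −78 °C; (CH2O)n, −78 → 23 °C
Reagents that add atoms: trimethylaluminium, C[Al](C)C; paraformaldehyde (formaldehyde), C=O
Why: Zirconium-catalysed Negishi syn-carboalumination adds CH3 (C15) and Al cis across the terminal alkyne, and the alanate (made with MeLi so that the alkenyl iodide is not exchanged) adds to formaldehyde with retention, giving the 4E allylic alcohol.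

**Step 5**
Reactants: 10 (2E,6Z)-7-iodo-3-methylocta-2,6-dien-1-ol; 11 methyl (S)-oxiran-2-ylacetate
Product: 14 methyl (3R,5Z,9E)-3,11-dihydroxy-5,9-dimethylundeca-5,9-dienoate, via dilithio species 12 (not isolated), via bis(bromomagnesium) species 13 (not isolated)
Conditions: t-BuLi (3.1 equiv), Et2O, −78 °C; MgBr2·OEt2, −78 → −20 °C; CuI (copper monoiodide, 10 mol %), 11, THF, −40 → −20 °C
Reagents that add atoms: none
Why: Iodine–lithium exchange is stereoretentive, and the copper-catalysed alkenyl Grignard opens the 3,4-epoxybutanoate at its CH2 terminus without touching the ester, so C8 (R) comes unchanged from the S epoxide and the 1(10)Z geometry is kept.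

**Step 6**
Reactants: 14 methyl (3R,5Z,9E)-3,11-dihydroxy-5,9-dimethylundeca-5,9-dienoate
Product: 15 (3R,5Z,9E)-3,11-dihydroxy-N-methoxy-N,5,9-trimethylundeca-5,9-dienamide
Conditions: MeNH(OMe)·HCl, i-PrMgCl, THF, −20 → 0 °C
Reagents that add atoms: N,O-dimethylhydroxylamine hydrochloride, CNOC.Cl
Why: Chloromagnesium methoxy(methyl)amide aminolyses the ester to the Weinreb amide while both hydroxyls sit as magnesium alkoxides, which suppresses β-elimination.

**Step 7**
Reactants: 15 (3R,5Z,9E)-3,11-dihydroxy-N-methoxy-N,5,9-trimethylundeca-5,9-dienamide; 16 ethyl vinyl ether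
Product: 19 (5R)-2-hydroxy-5-[(2Z,6E)-8-hydroxy-2,6-dimethylocta-2,6-dien-1-yl]-2-methyldihydrofuran-3(2H)-one, via 1-ethoxyvinyllithium 17 (not isolated), via ethoxy enone 18 (not isolated)
Conditions: 16, t-BuLi, THF, −78 → 0 °C; 15, −78 → 0 °C; then 1 M HCl, THF, 0 → 23 °C
Reagents that add atoms: water, O
Why: The Weinreb amide takes up one 1-ethoxyvinyllithium (acyl anion equivalent) through a stable chelate, and acid hydrolysis of the enol ether unveils the 1,2-diketone, which the C8 hydroxyl traps as the five-membered hemiketal, tying up O8 and leaving C7 as the only enolisable position.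

**Step 8**
Reactants: 19 (5R)-2-hydroxy-5-[(2Z,6E)-8-hydroxy-2,6-dimethylocta-2,6-dien-1-yl]-2-methyldihydrofuran-3(2H)-one
Product: 20 (5R)-2-hydroxy-5-{(2Z)-5-[(2S,3S)-3-(hydroxymethyl)-2-methyloxiran-2-yl]-2-methylpent-2-en-1-yl}-2-methyldihydrofuran-3(2H)-one
Conditions: Ti(OiPr)4, L-(+)-diethyl tartrate, t-BuOOH, 4 Å molecular sieves, CH2Cl2, −20 °C
Reagents that add atoms: tert-butyl hydroperoxide, CC(C)(C)OO
Why: Sharpless asymmetric epoxidation acts only on the allylic alcohol, and L-(+)-tartrate delivers oxygen to the face that gives the 4S,5S epoxide (the same sense as geraniol to its 2S,3S epoxide), leaving the isolated Z-alkene untouched.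

**Step 9**
Reactants: 20 (5R)-2-hydroxy-5-{(2Z)-5-[(2S,3S)-3-(hydroxymethyl)-2-methyloxiran-2-yl]-2-methylpent-2-en-1-yl}-2-methyldihydrofuran-3(2H)-one
Product: 21 (5R)-5-{(2Z)-5-[(2S,3R)-3-formyl-2-methyloxiran-2-yl]-2-methylpent-2-en-1-yl}-2-hydroxy-2-methyldihydrofuran-3(2H)-one
Conditions: Dess–Martin periodinane, pyridine, CH2Cl2, 0 → 23 °C
Reagents that add atoms: none
Why: Dess–Martin oxidation converts the primary epoxy alcohol to the epoxy aldehyde under buffered neutral conditions that leave the tertiary lactol hydroxyl and the epoxide untouched (the oxirane C3 descriptor changes from S to R by priority only, not by inversion).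

**Step 10**
Reactants: 21 (5R)-5-{(2Z)-5-[(2S,3R)-3-formyl-2-methyloxiran-2-yl]-2-methylpent-2-en-1-yl}-2-hydroxy-2-methyldihydrofuran-3(2H)-one
Product: 22 (5R)-5-{(2Z)-5-[(2S,3R)-3-formyl-2-methyloxiran-2-yl]-2-methylpent-2-en-1-yl}-2-methyl-2,3-bis(trimethylsilyloxy)-2,5-dihydrofuran
Conditions: lithium 2,2,6,6-tetramethylpiperidide (2.3 equiv), Me3SiCl (5 equiv, present in situ), THF, −78 °C
Reagents that add atoms: chlorotrimethylsilane, C[Si](C)(C)Cl
Why: In situ-quench enolisation with a hindered, non-nucleophilic amide silylates the lactol oxygen and the only enolisable position (C7) in one operation, while the aldehyde is not attacked and its only α-hydrogen, which sits on the oxirane ring, is not removed because the oxiranyl enolate would be too strained.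

**Step 11**
Reactants: 23 angelic acid
Product: 24 (Z)-2-methylbut-2-enoic 2,4,6-trichlorobenzoic anhydride
Conditions: 2,4,6-Cl3C6H2COCl (1.0 equiv), Et3N (1.05 equiv), THF, 0 → 23 °C; filter off Et3N·HCl under argon; concentrate; take up in toluene (stock solution, used the same day)
Reagents that add atoms: 2,4,6-trichlorobenzoyl chloride, O=C(Cl)c1c(Cl)cc(Cl)cc1Cl
Why: Yamaguchi mixed anhydride formation, in which triethylammonium angelate is O-acylated by the aroyl chloride under mild conditions without a nucleophilic catalyst, so the Z double bond is not isomerised; the two ortho chlorines shield the aroyl carbonyl, so later nucleophiles attack only the angeloyl carbonyl, and one batch serves steps 12 and 13.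

**Step 12**
Reactants: 22 (5R)-5-{(2Z)-5-[(2S,3R)-3-formyl-2-methyloxiran-2-yl]-2-methylpent-2-en-1-yl}-2-methyl-2,3-bis(trimethylsilyloxy)-2,5-dihydrofuran; 24 (Z)-2-methylbut-2-enoic 2,4,6-trichlorobenzoic anhydride
Product: 27 6-O-angeloyl macrocyclic lactol (4S,5S,6S,7S,8R; C12 anomers), via ammonium aldolate 25 (not isolated), via silyl ketal angelate 26 (not isolated)
Conditions: Bu4N[Ph3SiF2] (1.05 equiv), THF, −78 °C, 0.002 M; then 24 (1.5 equiv, toluene solution), −78 → −40 °C; then Bu4NF/AcOH (1:1), THF, 0 °C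
Reagents that add atoms: none
Why: A fluoride-promoted Mukaiyama-type aldol at high dilution closes the ten-membered ring at C6–C7, where attack on the enolate face anti to the C9 substituent sets 7S (trans fusion), the open transition state of the metal-free enolate gives the syn aldol and Felkin–Anh attack anti to the epoxide C–O bond gives 6S (both controls matched), and the aldolate is trapped by the Yamaguchi mixed anhydride 24, which transfers angeloyl without Z-to-E isomerisation.

**Step 13**
Reactants: 27 6-O-angeloyl macrocyclic lactol (4S,5S,6S,7S,8R; C12 anomers); 24 (Z)-2-methylbut-2-enoic 2,4,6-trichlorobenzoic anhydride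
Product: 30 (1(10)Z,4S,5S,6S,7S,8R,11R)-6,11-bis(angeloyloxy)-4,5-epoxygermacr-1(10)-en-8,12-olide, via chloromagnesium lactolate 28 (not isolated), via chloromagnesium lactone alkoxide 29 (not isolated)
Conditions: t-BuMgCl (1.0 equiv), THF, −40 → 23 °C; then 24 (2.0 equiv, toluene solution), 23 → 40 °C
Reagents that add atoms: none
Why: Proposed new method: the chloromagnesium salt of the lactol is the tetrahedral intermediate of a benzilic ester rearrangement, and O–Mg–O chelation between the hemiketal oxygen and the C11 ketone holds the C12–CH3 bond over the carbonyl π* orbital so that methyl shifts from C12 to C11 across the face anti to the C6 branch, which turns C12 into the lactone carbonyl and gives the 11R tertiary magnesium alkoxide that the mixed anhydride acylates in the same flask; the closest known reactions are the benzilic ester/α-ketol (saccharinic acid type) rearrangement and the acylation of tertiary magnesium alkoxides by anhydrides.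

**Step 14**
Reactants: 30 (1(10)Z,4S,5S,6S,7S,8R,11R)-6,11-bis(angeloyloxy)-4,5-epoxygermacr-1(10)-en-8,12-olide
Product: 31 (1R,4S,5S,6S,7S,8R,10S,11R)-6,11-bis(angeloyloxy)-1,10:4,5-diepoxygermacran-8,12-olide (CNP0219924.1)
Conditions: 1,2:4,5-di-O-isopropylidene-β-D-erythro-2,3-hexodiulo-2,6-pyranose (30 mol %), KHSO5 (as 2KHSO5·KHSO4·K2SO4), K2CO3, Bu4NHSO4, Na2B4O7 buffer, MeCN/CH2(OMe)2/H2O, 0 °C
Reagents that add atoms: potassium peroxymonosulfate, [K+].[O-]S(=O)(=O)OO
Why: Shi epoxidation with the D-fructose-derived ketone attacks only the electron-rich trisubstituted ring alkene (the angelate alkenes are electron-poor), and its spiro transition state, with the lone olefinic hydrogen in the hindered quadrant, predicts oxygen delivery to the face that gives the 1R,10S cis-epoxide.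

**Compound list**
1 | but-2-yn-1-ol | CC#CCO | starting material
2 | sodium bis(2-methoxyethoxy) cyclic alkenylalanate (2,5-dihydro-1,2-oxaaluminole ate complex) | CC1=CCO[Al-]1(OCCOC)OCCOC.[Na+] | intermediate
3 | (Z)-3-iodobut-2-en-1-ol | C/C(I)=C/CO | intermediate
4 | (Z)-1-bromo-3-iodobut-2-ene | C/C(I)=C/CBr | intermediate
5 | trimethyl(prop-1-yn-1-yl)silane | CC#C[Si](C)(C)C | starting material
6 | [3-(trimethylsilyl)prop-2-yn-1-yl]lithium | [Li]CC#C[Si](C)(C)C | intermediate
7 | (Z)-(6-iodohept-5-en-1-yn-1-yl)trimethylsilane | C/C(I)=C/CCC#C[Si](C)(C)C | intermediate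
8 | (Z)-6-iodohept-5-en-1-yne | C/C(I)=C/CCC#C | intermediate
9 | dimethyl[(1E,5Z)-6-iodo-2-methylhepta-1,5-dien-1-yl]alane | C/C(I)=C/CC/C(C)=C/[Al](C)C | intermediate
10 | (2E,6Z)-7-iodo-3-methylocta-2,6-dien-1-ol | C/C(I)=C/CC/C(C)=C/CO | intermediate
11 | methyl (S)-oxiran-2-ylacetate | COC(=O)C[C@H]1CO1 | starting material
12 | lithium (2E,6E)-7-lithio-3-methylocta-2,6-dien-1-olate | C/C([Li])=C/CC/C(C)=C/CO[Li] | intermediate
13 | bis(bromomagnesium) analogue of 12 (alkenylmagnesium bromide, bromomagnesium alkoxide) | C/C([Mg]Br)=C/CC/C(C)=C/CO[Mg]Br | intermediate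
14 | methyl (3R,5Z,9E)-3,11-dihydroxy-5,9-dimethylundeca-5,9-dienoate | COC(=O)C[C@H](O)C/C(C)=C\CC/C(C)=C/CO | intermediate
15 | (3R,5Z,9E)-3,11-dihydroxy-N-methoxy-N,5,9-trimethylundeca-5,9-dienamide | CON(C)C(=O)C[C@H](O)C/C(C)=C\CC/C(C)=C/CO | intermediate
16 | ethyl vinyl ether | C=COCC | starting material
17 | (1-ethoxyvinyl)lithium | [Li]C(=C)OCC | intermediate
18 | (5R,7Z,11E)-2-ethoxy-5,13-dihydroxy-7,11-dimethyltrideca-1,7,11-trien-3-one | CCOC(=C)C(=O)C[C@H](O)C/C(C)=C\CC/C(C)=C/CO | intermediate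
19 | (5R)-2-hydroxy-5-[(2Z,6E)-8-hydroxy-2,6-dimethylocta-2,6-dien-1-yl]-2-methyldihydrofuran-3(2H)-one (C2 anomers) | CC1(O)O[C@H](C/C(C)=C\CC/C(C)=C/CO)CC1=O | intermediate
20 | (5R)-2-hydroxy-5-{(2Z)-5-[(2S,3S)-3-(hydroxymethyl)-2-methyloxiran-2-yl]-2-methylpent-2-en-1-yl}-2-methyldihydrofuran-3(2H)-one | CC1(O)O[C@H](C/C(C)=C\CC[C@]2(C)O[C@H]2CO)CC1=O | intermediate
21 | (5R)-5-{(2Z)-5-[(2S,3R)-3-formyl-2-methyloxiran-2-yl]-2-methylpent-2-en-1-yl}-2-hydroxy-2-methyldihydrofuran-3(2H)-one | CC1(O)O[C@H](C/C(C)=C\CC[C@]2(C)O[C@H]2C=O)CC1=O | intermediate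
22 | (5R)-5-{(2Z)-5-[(2S,3R)-3-formyl-2-methyloxiran-2-yl]-2-methylpent-2-en-1-yl}-2-methyl-2,3-bis(trimethylsilyloxy)-2,5-dihydrofuran | CC1(O[Si](C)(C)C)O[C@H](C/C(C)=C\CC[C@]2(C)O[C@H]2C=O)C=C1O[Si](C)(C)C | intermediate
23 | angelic acid, (Z)-2-methylbut-2-enoic acid | C/C=C(/C)C(=O)O | starting material
24 | (Z)-2-methylbut-2-enoic 2,4,6-trichlorobenzoic anhydride | C/C=C(/C)C(=O)OC(=O)c1c(Cl)cc(Cl)cc1Cl | intermediate
25 | tetrabutylammonium C6-alkoxide of the macrocyclic aldol: (1(10)Z)-4,5-epoxy ten-membered ring trans-fused at C7–C8 to 2-methyl-2-(trimethylsilyloxy)furan-3(2H)-one (ring O on C8, ketone C11 on C7); 4S,5S,6S,7R,8R | CCCC[N+](CCCC)(CCCC)CCCC.[O-][C@H]1[C@@H]2[C@@H](C/C(C)=C\CC[C@]3(C)O[C@@H]13)OC(C)(O[Si](C)(C)C)C2=O | intermediate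
26 | 6-O-angeloyl derivative of the aldol, C12 trimethylsilyl ketal; 4S,5S,6S,7S,8R | C/C=C(/C)C(=O)O[C@H]1[C@@H]2[C@@H](C/C(C)=C\CC[C@]3(C)O[C@@H]13)OC(C)(O[Si](C)(C)C)C2=O | intermediate
27 | 6-O-angeloyl macrocyclic lactol: (1(10)Z)-4,5-epoxy ten-membered ring trans-fused at C7–C8 to 2-hydroxy-2-methylfuran-3(2H)-one; 4S,5S,6S,7S,8R, C12 anomers | C/C=C(/C)C(=O)O[C@H]1[C@@H]2[C@@H](C/C(C)=C\CC[C@]3(C)O[C@@H]13)OC(C)(O)C2=O | intermediate
28 | chloromagnesium salt of lactol 27 | C/C=C(/C)C(=O)O[C@H]1[C@@H]2[C@@H](C/C(C)=C\CC[C@]3(C)O[C@@H]13)OC(C)(O[Mg]Cl)C2=O | intermediate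
29 | chloromagnesium 11-alkoxide of (1(10)Z,4S,5S,6S,7S,8R,11R)-6-angeloyloxy-4,5-epoxy-11-hydroxygermacr-1(10)-en-8,12-olide | C/C=C(/C)C(=O)O[C@H]1[C@@H]2[C@@H](C/C(C)=C\CC[C@]3(C)O[C@@H]13)OC(=O)[C@]2(C)O[Mg]Cl | intermediate
30 | (1(10)Z,4S,5S,6S,7S,8R,11R)-6,11-bis(angeloyloxy)-4,5-epoxygermacr-1(10)-en-8,12-olide | C/C=C(/C)C(=O)O[C@H]1[C@@H]2[C@@H](C/C(C)=C\CC[C@]3(C)O[C@@H]13)OC(=O)[C@]2(C)OC(=O)/C(C)=C\C | intermediate
31 | (1R,4S,5S,6S,7S,8R,10S,11R)-6,11-bis(angeloyloxy)-1,10:4,5-diepoxygermacran-8,12-olide (CNP0219924.1) | C/C=C(/C)C(=O)O[C@H]1[C@@H]2[C@@H](C[C@]3(C)O[C@@H]3CC[C@]3(C)O[C@@H]13)OC(=O)[C@]2(C)OC(=O)/C(C)=C\C | target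

**Step count and risks**
Total steps: 14. Longest linear sequence: 13 (steps 1–10 and 12–14 from but-2-yn-1-ol; step 11 is a one-step branch from angelic acid; 5, 11, 16 and 23 enter as purchased materials).

Most likely to fail:

Step 12 (ring closure). Risks: no C6–C7 closure, cis ring fusion, the C6 epimer, or premature loss of the silyl ketal. Fallback, setting out from 22 and coming back at 26: bromination of the enol silane with N-bromosuccinimide (THF, −78 °C) gives α-bromo ketone F1. Slow addition of SmI2 (2.1 equiv, THF, −78 °C, high dilution, never in excess) forms the trivalent samarium enolate. Its chelated chair-type intramolecular Reformatsky aldol, a known medium-ring closure, is expected to give the anti aldol, the 6R macrocyclic alcohol F2. Mitsunobu esterification of F2 with 23 (PPh3, diisopropyl azodicarboxylate, toluene, 0 °C) inverts C6 and gives 26, which is desilylated to 27 as in step 12.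

Step 13 (the new 1,2-shift with acyl capture). Risks: loss of the C6 angelate by β-elimination, ring opening of the lactolate, or an unreactive tertiary alkoxide. Fallback with known chemistry, setting out from 27 and coming back at 30: NaH (1.0 equiv, THF, 0 °C) forms the sodium lactolate, which undergoes the classical alkoxide-driven benzilic ester rearrangement and gives, after NH4Cl work-up, 11-hydroxy lactone F3. Separately, 23 is converted with 1-chloro-N,N,2-trimethylprop-1-en-1-amine (CH2Cl2, 0 °C) into angeloyl chloride F4. Deprotonation of F3 with LiN(SiMe3)2 (THF, −78 °C) and acylation with F4 gives 30.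

Step 14 (facial selectivity on the macrocycle). Risk: the ring exposes only one alkene face, and reagent control may not override it. Fallback, setting out from 30 and coming back at 31: N-bromosuccinimide in THF/H2O (0 °C) gives bromohydrin F5 (Br at C1, OH at C10, anti addition). Ag2O (THF, 23 °C) then closes the oxirane with inversion at C1. This places the oxygen on the face opposite to the one an electrophilic oxidant attacks, so it gives 31 if direct epoxidation delivers the 1S,10R epimer.

**Further compounds**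
F1 | step 12 | α-bromo ketone: (5R)-4-bromo-5-{(2Z)-5-[(2S,3R)-3-formyl-2-methyloxiran-2-yl]-2-methylpent-2-en-1-yl}-2-methyl-2-(trimethylsilyloxy)dihydrofuran-3(2H)-one (C2, C4 epimers) | CC1(O[Si](C)(C)C)O[C@H](C/C(C)=C\CC[C@]2(C)O[C@H]2C=O)C(Br)C1=O
F2 | step 12 | 6R macrocyclic alcohol (C6 epimer of the free alcohol of 26; 4S,5S,6R,7R,8R; C12 trimethylsilyl ketal) | O[C@@H]1[C@@H]2[C@@H](C/C(C)=C\CC[C@]3(C)O[C@@H]13)OC(C)(O[Si](C)(C)C)C2=O
F3 | step 13 | (1(10)Z,4S,5S,6S,7S,8R,11R)-6-angeloyloxy-4,5-epoxy-11-hydroxygermacr-1(10)-en-8,12-olide | C/C=C(/C)C(=O)O[C@H]1[C@@H]2[C@@H](C/C(C)=C\CC[C@]3(C)O[C@@H]13)OC(=O)[C@]2(C)O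
F4 | step 13 | angeloyl chloride, (Z)-2-methylbut-2-enoyl chloride | C/C=C(/C)C(Cl)=O
F5 | step 14 | (1S,10S)-1-bromo-10-hydroxy bromohydrin of 30 (4S,5S,6S,7S,8R,11R) | C/C=C(/C)C(=O)O[C@H]1[C@@H]2[C@@H](C[C@](C)(O)[C@@H](Br)CC[C@]3(C)O[C@@H]13)OC(=O)[C@]2(C)OC(=O)/C(C)=C\C
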